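Slowness was what worried me in this flask, where J is fed over an hour onto a small charge of Q. Q carries J round to E through J.Q but also pairs off to Q2, and a catalyst that is being lost may leave a reversible change unfinished.

J 20 mM (fed, over 1.0 h); Q 0.26 mM; time 15 d; the fed solution adds 1.0 times the starting volume

    J + Q ⇌ J.Q (K1 = 35 M⁻¹, k1 = 1300 M⁻¹ h⁻¹)
    J.Q ⇌ Q + E (K2 = 0.054 M, k2 = 74 h⁻¹)
    2 Q → Q2 (k3 = 280 M⁻¹ h⁻¹)

- why nothing more happens at 15 d, or that something still does (forward and back rates have come level / all of J has reacted / no working catalyst is left / it is still moving)
- conversion of J at 15 d
- amount of E at 15 d, in percent of the J charged

- where a step has two of a species, its rate is k times that concentration squared, and two are used at each turn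
- amounts are per litre of the starting volume; all of the dose is in the solution fed
- the reaction counts as stopped when no species that holds the J changes by six tenths of a point or more over the second half of the time
- run time (flask): 15 d

I set the end point first: the first two steps join J to E with an overall constant of 1.89, so at level rates E holds 65.4% of the J charged. The charge of Q is 1.30% of that of J, so I took conversion and E as one number. With J.Q in steady state and Q held fixed, J ⇌ E is pseudo-first-order. At the charge of Q, diluted by the feed to half its concentration, its relaxation time is 5.81 h. The bench rule says a change is over after 5 half-lives, here 20.1 h, and 15 d is far longer. But the rule needs Q to stay, and its first half-life by the third step, 13.7 h, is shorter than those 5 half-lives. The ratio of that half-life to the relaxation time, 2.36, does not depend on the charge of Q, and the run lasts 26.3 times that first half-life of Q, so the rule had passed its border.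

I therefore replaced the falling curve of Q by its mean. Q stands at the reciprocal of one plus the time counted in its half-lives, and the mean fraction of its charge over the run is 12.6%. The exponent of a first-order approach adds up rate over time, so this mean costs nothing there, whereas the straight mean of start and end would be 4.11 times too large. The count of relaxation times, the mean fraction of Q times the run time over the relaxation time, came to 7.81. That left 0.0406% of the distance to equilibrium, so I committed to 65.4% with rates level.

The forecast said forward and back rates have come level, with 65.4% conversion and 65.4% of E, holding that “equilibrium is reached despite the decay”.

The simulation gave forward and back rates have come level, with 65.4% conversion and 65.4% of E. At 0.0417 d, the end of the feed, E already stood at 5.53% of the J charged and Q at 82.2% of its charge. The first two steps went on carrying J to E, with half of the conversion in by 0.241 d and 90.0% of it by 1.06 d, while my count passes 2.30 at 0.944 d. J stood at 35.5% of its charge at 3.00 d, and Q went on pairing off after that, so that at 15 d the catalyst stood as 4.08% Q, 0.494% J.Q and 95.4% Q2. For the neighbour flask with 0.10 mM of Q the count is 5.68, leaving 0.341% of the distance, and that flask held 65.2% of E at 15 d.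

The constants used here were set for the occasion; the flask was simulated.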